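**Retrosynthetic overview**

1. The (2R,3E,5E)-dienoic acid chain is cut at C14–C15 (carboalumination of alkyne 17, then Pd-catalysed coupling with vinyl iodide 21 made from methyl (S)-3-hydroxy-2-methylpropanoate) and at C9–C11 (Negishi coupling of enol triflate 15); the acid is unveiled last by oxidation.
2. Triflate 15 comes from trans-decalone 13, and 13 from the Δ5-octalone 12 by hydrogen-atom-transfer hydrogenation, which sets C5.
3. Key disconnection: ring B of 12 is opened at C7–C8 and C5=C6 to the monocyclic 1,3-diketone 9 and a two-carbon vinylphosphonium unit (C6, C7); forward, conjugate addition of the C8 enolate and intramolecular Wittig closure form both bonds in one flask.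
4. Enabling feature: in 9 the ring A carbonyl C5 sits between two fully substituted carbons (C4 with its gem-dimethyl group, quaternary C10), so it cannot enolise and the only acidic C–H is at C8 of the propanoyl group; nucleophilic C8 and electrophilic C5 are 1,4-related through C9–C10, the spacing a C2 unit closes to six-membered ring B, and the C9 carbonyl remains as the handle for the C8=C9 alkene and the side chain.
5. Diketone 9 derives from (R)-2-allyl-2,6,6-trimethylcyclohexanone 4 (Pd-catalysed decarboxylative asymmetric allylation sets C10); ring order: ring A is bought in 1, ring B is formed in step 7.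

Key step: step 7

Numbering: labdane-type numbering of the target is used for all compounds: ring A = C1–C5 and C10, ring B = C5–C10, methyl groups on C4 (two), C8 and C10, side chain C11–C18 with C18 the carboxyl carbon.
Assumption: compounds 11–13 are mixtures of epimers at the methyl-bearing C8 (and 8 at its carbinol carbon); these centres are left undefined in the SMILES because the carbinol is oxidised in step 6 and C8 becomes trigonal in step 9.
Assumption: the (R)-ligand in step 2 is taken to give the mirror image of the known sense of the (S)-ligand with 2-alkylcyclohexanone enol carbonates; any minor enantiomer of the decalin series becomes a diastereomer after step 15 and is to be removed there.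
Assumption: vinyltriphenylphosphonium bromide and (4-bromobut-1-yn-1-yl)trimethylsilane are treated as purchased reagents.

**Route**

Step 1
Reactants: 1 2,2,6-trimethylcyclohexan-1-one
Product: 3 allyl 2,6,6-trimethylcyclohex-1-en-1-yl carbonate, via lithium enolate 2 (not isolated)
Conditions: LiN(SiMe3)2, THF, 0 °C; then ClCO2CH2CH=CH2, −78 → 25 °C
Reagents that add atoms: allyl chloroformate, C=CCOC(=O)Cl
Why: Ketone 1 has a single α-hydrogen, so one tetrasubstituted lithium enolate forms, and the hard chloroformate acylates it on oxygen (enol carbonate formation).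

Step 2
Reactants: 3 allyl 2,6,6-trimethylcyclohex-1-en-1-yl carbonate
Product: 4 (R)-2-allyl-2,6,6-trimethylcyclohexan-1-one
Conditions: Pd2(dba)3 (2.5 mol %), (R)-t-Bu-PHOX (6 mol %), THF, 25 °C
Reagents that add atoms: none
Why: Tsuji-type decarboxylative asymmetric allylic alkylation: oxidative addition of zerovalent palladium to the allyl carbonate and loss of CO2 give a π-allylpalladium enolate that recombines inside the chiral pocket of the P,N-ligand, which sets the quaternary stereocentre C10 (R in 4) by ligand control.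

Step 3
Reactants: 4 (R)-2-allyl-2,6,6-trimethylcyclohexan-1-one
Product: 5 (R)-2,2,6-trimethyl-6-[(E)-prop-1-en-1-yl]cyclohexan-1-one
Conditions: RuHCl(CO)(PPh3)3 (5 mol %), toluene, 80 °C
Reagents that add atoms: none
Why: Ruthenium hydride alkene isomerisation (hydrometalation and β-hydride elimination) should move the terminal double bond into the more stable internal position and stop there, because the next carbon (C10) is quaternary; the E/Z ratio is irrelevant for step 4.

Step 4
Reactants: 5 (R)-2,2,6-trimethyl-6-[(E)-prop-1-en-1-yl]cyclohexan-1-one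
Product: 7 (R)-1,3,3-trimethyl-2-oxocyclohexane-1-carbaldehyde, via secondary ozonide 6 (not isolated)
Conditions: O3, CH2Cl2, −78 °C; then Me2S, −78 → 25 °C
Reagents that add atoms: ozone, [O-][O+]=O
Why: Ozonolysis with reductive work-up (Criegee mechanism) cleaves the propenyl double bond and leaves C9 as an aldehyde on the quaternary centre; neither carbonyl group of 7 has an α-hydrogen, so C10 cannot epimerise.

Step 5
Reactants: 7 (R)-1,3,3-trimethyl-2-oxocyclohexane-1-carbaldehyde
Product: 8 (6R)-6-(1-hydroxypropyl)-2,2,6-trimethylcyclohexan-1-one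
Conditions: EtMgBr, THF, −78 °C; then aq. NH4Cl at −78 °C
Reagents that add atoms: ethylmagnesium bromide, CC[Mg]Br
Why: Grignard addition should be chemoselective for the aldehyde over the ketone flanked by two quaternary carbons, and the cold quench suppresses retro-aldol cleavage of the β-oxido ketone; the new carbinol centre is uncontrolled and is removed in step 6.

Step 6
Reactants: 8 (6R)-6-(1-hydroxypropyl)-2,2,6-trimethylcyclohexan-1-one
Product: 9 (R)-2,2,6-trimethyl-6-propanoylcyclohexan-1-one
Conditions: Dess–Martin periodinane, CH2Cl2, 25 °C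
Reagents that add atoms: none
Why: Dess–Martin oxidation of the secondary alcohol under neutral conditions gives the non-enolisable-at-C10 1,3-diketone without retro-aldol or retro-Claisen cleavage.

Step 7
Reactants: 9 (R)-2,2,6-trimethyl-6-propanoylcyclohexan-1-one
Product: 12 (8aS)-2,5,5,8a-tetramethyl-3,5,6,7,8,8a-hexahydronaphthalen-1(2H)-one, via potassium enolate 10 (not isolated), via keto ylide 11 (not isolated)
Conditions: KN(SiMe3)2, THF, −78 °C; then CH2=CHPPh3Br, −78 → 65 °C
Reagents that add atoms: vinyltriphenylphosphonium bromide, C=C[P+](c1ccccc1)(c1ccccc1)c1ccccc1.[Br-]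
Why: The base removes the only acidic proton of 9 (C8–H of the propanoyl group, since C5=O has no α-hydrogen), and enolate 10 adds through carbon to the β-carbon of the vinylphosphonium salt (conjugate addition, forms C7–C8), which unmasks the non-stabilised ylide 11 at C6. The ylide then attacks the C5 carbonyl intramolecularly and the oxaphosphetane collapses with loss of Ph3PO (intramolecular Wittig olefination, forms C5=C6); the closest known reaction type is the Schweizer annulation of keto enolates with vinyltriphenylphosphonium bromide. Ring B is closed by 6-exo-trig attack of C6 on the C5 carbonyl carbon, and closure onto the C9 carbonyl would need a four-membered ring, so the Wittig step is site-selective. No stereocentre that survives to the target is created: C10 is quaternary and untouched, and the C8 epimers converge when C8 becomes trigonal in step 9. The step needs C- over O-alkylation of the enolate, which the soft cationic acceptor favours, and a Wittig closure at a carbonyl flanked by two quaternary carbons, which intramolecularity, the potassium counter-ion and heating are meant to secure.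

Step 8
Reactants: 12 (8aS)-2,5,5,8a-tetramethyl-3,5,6,7,8,8a-hexahydronaphthalen-1(2H)-one
Product: 13 (4aS,8aS)-2,5,5,8a-tetramethyloctahydronaphthalen-1(2H)-one
Conditions: Mn(dpm)3 (10 mol %), PhSiH3, t-BuOOH, i-PrOH, 25 °C
Reagents that add atoms: none
Why: Mukaiyama-type hydrogen-atom-transfer hydrogenation: a manganese hydride delivers a hydrogen atom to C6, and the tertiary C5 radical is quenched from the α face, away from the axial C10 and C4 methyl groups, so the new stereocentre C5 should carry H trans to the C10 methyl (the thermodynamically preferred trans-decalin).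

Step 9
Reactants: 13 (4aS,8aS)-2,5,5,8a-tetramethyloctahydronaphthalen-1(2H)-one
Product: 15 (4aS,8aS)-2,5,5,8a-tetramethyl-3,4,4a,5,6,7,8,8a-octahydronaphthalen-1-yl trifluoromethanesulfonate, via potassium enolate 14 (not isolated)
Conditions: KN(SiMe3)2, THF, −78 °C; then PhNTf2, −78 → 0 °C
Reagents that add atoms: N-phenylbis(trifluoromethanesulfonimide), O=S(=O)(N(c1ccccc1)S(=O)(=O)C(F)(F)F)C(F)(F)F
Why: C8 carries the only α-hydrogen of 13 (C10 is quaternary), so enolisation and O-triflation fix the tetrasubstituted C8=C9 double bond regiospecifically (enol triflate formation).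

Step 10
Reactants: 15 (4aS,8aS)-2,5,5,8a-tetramethyl-3,4,4a,5,6,7,8,8a-octahydronaphthalen-1-yl trifluoromethanesulfonate
Product: 16 trimethyl{4-[(4aS,8aS)-2,5,5,8a-tetramethyl-3,4,4a,5,6,7,8,8a-octahydronaphthalen-1-yl]but-1-yn-1-yl}silane
Conditions: BrCH2CH2C≡CSiMe3, Zn, LiCl, THF, 50 °C; then 15, Pd(OAc)2 (5 mol %), SPhos (10 mol %), THF/NMP, 60 °C
Reagents that add atoms: (4-bromobut-1-yn-1-yl)trimethylsilane, C[Si](C)(C)C#CCCBr
Why: Negishi sp2–sp3 cross-coupling: the alkylzinc bromide tolerates the silyl alkyne, the bulky electron-rich biaryl phosphine and LiCl should promote oxidative addition of the hindered enol triflate, and reductive elimination should outrun β-hydride elimination, which attaches C11–C14 to C9 with the ring alkene unchanged.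

Step 11
Reactants: 16 trimethyl{4-[(4aS,8aS)-2,5,5,8a-tetramethyl-3,4,4a,5,6,7,8,8a-octahydronaphthalen-1-yl]but-1-yn-1-yl}silane
Product: 17 (4aS,8aS)-1-(but-3-yn-1-yl)-2,5,5,8a-tetramethyl-3,4,4a,5,6,7,8,8a-octahydronaphthalene
Conditions: K2CO3 (cat.), MeOH, 25 °C
Reagents that add atoms: none
Why: Methoxide-mediated protodesilylation of the alkynylsilane frees the terminal alkyne needed for carboalumination and touches nothing else.

Step 12
Reactants: 18 methyl (S)-3-hydroxy-2-methylpropanoate
Product: 19 methyl (S)-3-[(tert-butyldimethylsilyl)oxy]-2-methylpropanoate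
Conditions: TBSCl, imidazole, CH2Cl2, 0 → 25 °C
Reagents that add atoms: tert-butyldimethylsilyl chloride, CC(C)(C)[Si](C)(C)Cl
Why: Silyl ether formation protects the primary alcohol, which later becomes the carboxyl carbon C18, without touching the stereocentre.

Step 13
Reactants: 19 methyl (S)-3-[(tert-butyldimethylsilyl)oxy]-2-methylpropanoate
Product: 20 (S)-3-[(tert-butyldimethylsilyl)oxy]-2-methylpropanal
Conditions: i-Bu2AlH, CH2Cl2, −78 °C
Reagents that add atoms: none
Why: Half-reduction of the ester stops at the tetrahedral aluminium hemiacetal at low temperature and gives the aldehyde on work-up; the α-stereocentre is kept by cold, non-basic handling and immediate use.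

Step 14
Reactants: 20 (S)-3-[(tert-butyldimethylsilyl)oxy]-2-methylpropanal
Product: 21 tert-butyl{[(2R,3E)-4-iodo-2-methylbut-3-en-1-yl]oxy}dimethylsilane
Conditions: CrCl2, CHI3, THF/1,4-dioxane, 0 → 25 °C
Reagents that add atoms: iodoform, IC(I)I
Why: Takai olefination: addition of the geminal dichromium reagent and anti-elimination should give the (E)-vinyl iodide (C15=C16) under conditions that do not epimerise the adjacent centre, whose descriptor changes from S to R only through the priority change.

Step 15
Reactants: 17 (4aS,8aS)-1-(but-3-yn-1-yl)-2,5,5,8a-tetramethyl-3,4,4a,5,6,7,8,8a-octahydronaphthalene; 21 tert-butyl{[(2R,3E)-4-iodo-2-methylbut-3-en-1-yl]oxy}dimethylsilane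
Product: 23 tert-butyl({(2R,3E,5E)-2,6-dimethyl-8-[(4aS,8aS)-2,5,5,8a-tetramethyl-3,4,4a,5,6,7,8,8a-octahydronaphthalen-1-yl]octa-3,5-dien-1-yl}oxy)dimethylsilane, via alkenylalane 22 (not isolated)
Conditions: AlMe3, Cp2ZrCl2 (20 mol %), CH2Cl2, 0 → 25 °C; then 21, Pd(PPh3)4 (5 mol %), ZnCl2 (cat.), THF, 25 °C
Reagents that add atoms: trimethylaluminium, C[Al](C)C
Why: Negishi zirconium-catalysed carboalumination adds methyl and aluminium syn across the terminal alkyne (methyl to C13), which sets the (E)-trisubstituted C13=C14 bond, and Pd-catalysed coupling of the alkenylalane with the (E)-alkenyl iodide proceeds with retention at both partners to give the (E,E)-diene.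

Step 16
Reactants: 23 tert-butyl({(2R,3E,5E)-2,6-dimethyl-8-[(4aS,8aS)-2,5,5,8a-tetramethyl-3,4,4a,5,6,7,8,8a-octahydronaphthalen-1-yl]octa-3,5-dien-1-yl}oxy)dimethylsilane
Product: 24 (2R,3E,5E)-2,6-dimethyl-8-[(4aS,8aS)-2,5,5,8a-tetramethyl-3,4,4a,5,6,7,8,8a-octahydronaphthalen-1-yl]octa-3,5-dien-1-ol
Conditions: Bu4NF, THF, 0 → 25 °C
Reagents that add atoms: none
Why: Fluoride-mediated cleavage of the silyl ether frees the primary alcohol; at the alcohol oxidation level the allylic C17–H is not acidic.

Step 17
Reactants: 24 (2R,3E,5E)-2,6-dimethyl-8-[(4aS,8aS)-2,5,5,8a-tetramethyl-3,4,4a,5,6,7,8,8a-octahydronaphthalen-1-yl]octa-3,5-dien-1-ol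
Product: 26 (2R,3E,5E)-2,6-dimethyl-8-[(4aS,8aS)-2,5,5,8a-tetramethyl-3,4,4a,5,6,7,8,8a-octahydronaphthalen-1-yl]octa-3,5-dienoic acid, via aldehyde 25 (not isolated)
Conditions: TEMPO (20 mol %), PhI(OAc)2, MeCN/H2O (pH 7 buffer), 0 → 25 °C
Reagents that add atoms: water, O
Why: Oxoammonium (TEMPO) oxidation takes the alcohol to the aldehyde and, through its hydrate, on to the acid in one flask under near-neutral conditions, which should keep the C17 stereocentre and leave the C15=C16 bond out of conjugation.

**Compound list**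

1 | 2,2,6-trimethylcyclohexan-1-one | CC1CCCC(C)(C)C1=O | starting material
2 | lithium 2,6,6-trimethylcyclohex-1-en-1-olate | [Li+].[O-]C1=C(C)CCCC1(C)C | intermediate (not isolated)
3 | allyl 2,6,6-trimethylcyclohex-1-en-1-yl carbonate | C=CCOC(=O)OC1=C(C)CCCC1(C)C | intermediate
4 | (R)-2-allyl-2,6,6-trimethylcyclohexan-1-one | C=CC[C@@]1(C)CCCC(C)(C)C1=O | intermediate
5 | (R)-2,2,6-trimethyl-6-[(E)-prop-1-en-1-yl]cyclohexan-1-one | C/C=C/[C@@]1(C)CCCC(C)(C)C1=O | intermediate
6 | (6R)-2,2,6-trimethyl-6-(5-methyl-1,2,4-trioxolan-3-yl)cyclohexan-1-one (secondary ozonide) | CC1OOC(O1)[C@@]2(C)CCCC(C)(C)C2=O | intermediate (not isolated)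
7 | (R)-1,3,3-trimethyl-2-oxocyclohexane-1-carbaldehyde | O=C[C@@]1(C)CCCC(C)(C)C1=O | intermediate
8 | (6R)-6-(1-hydroxypropyl)-2,2,6-trimethylcyclohexan-1-one | CCC(O)[C@@]1(C)CCCC(C)(C)C1=O | intermediate
9 | (R)-2,2,6-trimethyl-6-propanoylcyclohexan-1-one | CCC(=O)[C@@]1(C)CCCC(C)(C)C1=O | intermediate
10 | potassium 1-[(1R)-1,3,3-trimethyl-2-oxocyclohexyl]prop-1-en-1-olate | [K+].CC=C([O-])[C@@]1(C)CCCC(C)(C)C1=O | intermediate (not isolated)
11 | (6R)-2,2,6-trimethyl-6-[2-methyl-4-(triphenyl-λ5-phosphanylidene)butanoyl]cyclohexan-1-one | CC(CC=P(c1ccccc1)(c1ccccc1)c1ccccc1)C(=O)[C@@]2(C)CCCC(C)(C)C2=O | intermediate (not isolated)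
12 | (8aS)-2,5,5,8a-tetramethyl-3,5,6,7,8,8a-hexahydronaphthalen-1(2H)-one | CC1CC=C2C(C)(C)CCC[C@]2(C)C1=O | intermediate
13 | (4aS,8aS)-2,5,5,8a-tetramethyloctahydronaphthalen-1(2H)-one | CC1CC[C@H]2C(C)(C)CCC[C@]2(C)C1=O | intermediate
14 | potassium (4aS,8aS)-2,5,5,8a-tetramethyl-3,4,4a,5,6,7,8,8a-octahydronaphthalen-1-olate | [K+].CC1=C([O-])[C@@]2(C)CCCC(C)(C)[C@@H]2CC1 | intermediate (not isolated)
15 | (4aS,8aS)-2,5,5,8a-tetramethyl-3,4,4a,5,6,7,8,8a-octahydronaphthalen-1-yl trifluoromethanesulfonate | CC1=C(OS(=O)(=O)C(F)(F)F)[C@@]2(C)CCCC(C)(C)[C@@H]2CC1 | intermediate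
16 | trimethyl{4-[(4aS,8aS)-2,5,5,8a-tetramethyl-3,4,4a,5,6,7,8,8a-octahydronaphthalen-1-yl]but-1-yn-1-yl}silane | CC1=C(CCC#C[Si](C)(C)C)[C@@]2(C)CCCC(C)(C)[C@@H]2CC1 | intermediate
17 | (4aS,8aS)-1-(but-3-yn-1-yl)-2,5,5,8a-tetramethyl-3,4,4a,5,6,7,8,8a-octahydronaphthalene | CC1=C(CCC#C)[C@@]2(C)CCCC(C)(C)[C@@H]2CC1 | intermediate
18 | methyl (S)-3-hydroxy-2-methylpropanoate | C[C@@H](CO)C(=O)OC | starting material
19 | methyl (S)-3-[(tert-butyldimethylsilyl)oxy]-2-methylpropanoate | C[C@@H](CO[Si](C)(C)C(C)(C)C)C(=O)OC | intermediate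
20 | (S)-3-[(tert-butyldimethylsilyl)oxy]-2-methylpropanal | C[C@@H](CO[Si](C)(C)C(C)(C)C)C=O | intermediate
21 | tert-butyl{[(2R,3E)-4-iodo-2-methylbut-3-en-1-yl]oxy}dimethylsilane | C[C@@H](CO[Si](C)(C)C(C)(C)C)/C=C/I | intermediate
22 | dimethyl{(1E)-2-methyl-4-[(4aS,8aS)-2,5,5,8a-tetramethyl-3,4,4a,5,6,7,8,8a-octahydronaphthalen-1-yl]but-1-en-1-yl}alumane | CC1=C(CC/C(C)=C/[Al](C)C)[C@@]2(C)CCCC(C)(C)[C@@H]2CC1 | intermediate (not isolated)
23 | tert-butyl({(2R,3E,5E)-2,6-dimethyl-8-[(4aS,8aS)-2,5,5,8a-tetramethyl-3,4,4a,5,6,7,8,8a-octahydronaphthalen-1-yl]octa-3,5-dien-1-yl}oxy)dimethylsilane | CC1=C(CC/C(C)=C/C=C/[C@@H](C)CO[Si](C)(C)C(C)(C)C)[C@@]2(C)CCCC(C)(C)[C@@H]2CC1 | intermediate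
24 | (2R,3E,5E)-2,6-dimethyl-8-[(4aS,8aS)-2,5,5,8a-tetramethyl-3,4,4a,5,6,7,8,8a-octahydronaphthalen-1-yl]octa-3,5-dien-1-ol | CC1=C(CC/C(C)=C/C=C/[C@@H](C)CO)[C@@]2(C)CCCC(C)(C)[C@@H]2CC1 | intermediate
25 | (2R,3E,5E)-2,6-dimethyl-8-[(4aS,8aS)-2,5,5,8a-tetramethyl-3,4,4a,5,6,7,8,8a-octahydronaphthalen-1-yl]octa-3,5-dienal | CC1=C(CC/C(C)=C/C=C/[C@@H](C)C=O)[C@@]2(C)CCCC(C)(C)[C@@H]2CC1 | intermediate (not isolated)
26 | (2R,3E,5E)-2,6-dimethyl-8-[(4aS,8aS)-2,5,5,8a-tetramethyl-3,4,4a,5,6,7,8,8a-octahydronaphthalen-1-yl]octa-3,5-dienoic acid (CNP0106052.1) | CC1=C(CC/C(C)=C/C=C/[C@@H](C)C(=O)O)[C@@]2(C)CCCC(C)(C)[C@@H]2CC1 | target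

**Step count and risks**

Total step count: 17. Longest linear sequence: 14 steps (steps 1–11 and 15–17); steps 12–14 make the side-chain fragment in parallel.

Steps most likely to fail:

1. Step 7. What may go wrong: after the conjugate addition the ylide carbon may not reach the C5 carbonyl, which is flanked by two quaternary carbons, so that proton transfer, O-alkylation or oligomerisation of the ylide outruns ring closure. Fallback (reductive carbonyl coupling in place of ylide olefination), setting out from 9: the potassium enolate of 9 is allylated at C8 (KN(SiMe3)2, THF, −78 °C; allyl bromide) to give (6R)-2,2,6-trimethyl-6-(2-methylpent-4-enoyl)cyclohexan-1-one F1. Ozonolysis (O3, CH2Cl2, −78 °C; Me2S) then cleaves the terminal alkene to 3-methyl-4-oxo-4-[(1R)-1,3,3-trimethyl-2-oxocyclohexyl]butanal F2, whose aldehyde carbon is C6. Intramolecular McMurry coupling (TiCl3, Zn–Cu couple, DME, reflux, slow addition) should join C6 to the C5 carbonyl carbon through a six-membered ring and give the C5=C6 alkene, which comes back to the route at 12. The aldehyde is the most easily reduced carbonyl group, and coupling with the C9 ketone would need a four-membered ring.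

2. Step 10. What may go wrong: oxidative addition and transmetalation at the tetrasubstituted triflate, flanked by the quaternary C10 and the C8 methyl group, may be slow, so that cleavage of the triflate back to the ketone or reduction competes. Fallback (carbonyl addition and dehydration in place of cross-coupling), setting out from 13: [4-(trimethylsilyl)but-3-yn-1-yl]magnesium bromide, made from the bromide and Mg, is added in the presence of CeCl3 (THF, −78 → 0 °C) to give (4aS,8aS)-2,5,5,8a-tetramethyl-1-[4-(trimethylsilyl)but-3-yn-1-yl]decahydronaphthalen-1-ol F3. Dehydration (SOCl2, pyridine, 0 °C, then equilibration of any exocyclic isomer with catalytic TsOH in toluene) should favour the tetrasubstituted C8=C9 alkene and comes back to the route at 16.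

3. Step 8. What may go wrong: hydrogen delivery to the C5 radical from the β face (poor facial selectivity), or sluggish hydrogen-atom transfer to the hindered alkene, would erode the trans ring fusion. Fallback (exhaustive surface hydrogenation and re-oxidation in place of radical hydrogen-atom transfer), setting out from 12: hydrogenation over PtO2 (H2, AcOH) should add hydrogen from the α face, away from the C10 methyl and the axial C4 methyl group, and also reduces the C9 carbonyl, giving (4aS,8aS)-2,5,5,8a-tetramethyldecahydronaphthalen-1-ol F4. Dess–Martin oxidation then comes back to the route at 13.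

Further compounds
F1 | step 7 | (6R)-2,2,6-trimethyl-6-(2-methylpent-4-enoyl)cyclohexan-1-one | C=CCC(C)C(=O)[C@@]1(C)CCCC(C)(C)C1=O
F2 | step 7 | 3-methyl-4-oxo-4-[(1R)-1,3,3-trimethyl-2-oxocyclohexyl]butanal | O=CCC(C)C(=O)[C@@]1(C)CCCC(C)(C)C1=O
F3 | step 10 | (4aS,8aS)-2,5,5,8a-tetramethyl-1-[4-(trimethylsilyl)but-3-yn-1-yl]decahydronaphthalen-1-ol | CC1CC[C@H]2C(C)(C)CCC[C@]2(C)C1(O)CCC#C[Si](C)(C)C
F4 | step 8 | (4aS,8aS)-2,5,5,8a-tetramethyldecahydronaphthalen-1-ol | CC1CC[C@H]2C(C)(C)CCC[C@]2(C)C1O
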